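Assumption: TBS is tert‑butyldimethylsilyl and TBSO its ether. O1, C2–C5 are the butenolide atoms and O1', C2', C3', C3a', C4'–C7', C7a' those of the hexahydrobenzofuran (ring B). The SMILES is read as 3R in ring A and 2'R, 6'S, 7a'R in ring B. Compounds 24, 27 and 31 are taken as commercial.

## Structural features

The target is a nor‑carotenoid in which a (3R)‑3‑hydroxy‑2,6,6‑trimethylcyclohexenyl ring (ring A) is joined through a C≡C bond to an all‑E tetraene with a methyl group at each end. The tetraene ends in the exocyclic (Z)‑alkene of a γ‑ylidenebutenolide (O1, C2–C5). Butenolide C3 carries C2' of a 2,4,5,6,7,7a‑hexahydro‑1‑benzofuran, a dihydrofuran fused to a cyclohexane through the alkene carbon C3a' and the quaternary C7a'. Ring B holds three stereocentres: C2' (R) and C7a' (R) flank O1', and C6' (S) is 1,3 to C7a' across C7', with O1' trans to the C6' hydroxyl. The ring A carbinol is remote and has the same spatial sense as C6', so both rings can come from one enantiopure cyclohexenyl unit. Fragile elements are the polyenyne (light, oxygen, acid), the enol lactone (base, nucleophiles) and the C2'–O1' bond, which is doubly allylic and ionises under acid with loss of the C2' configuration. The real difficulty is the fully substituted C7a', whose oxygen must sit on the face away from the C6' hydroxyl, together with a C2' centre that no ring substituent can control. The key step uses the fact that C3a' and C7a' are neighbours: an epoxide across them, syn to the C6' oxygen, is opened at C7a' from the rear by a hydroxyl on C2'. This closes O1'–C7a' with inversion and leaves on C3a' a hydroxyl that can later leave only toward C3'.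

## Logic of the disconnections

36 from 35: the two O–Si bonds are cut last. Both carbinols carry the same silyl group, so one buffered fluoride step frees them. The forward step must avoid acid (C2' ionisation) and free base (enol lactone).

35 from 23 and 32: the exocyclic C5=C bond is cut. This divides the molecule into two halves of similar size, makes the butenolide γ‑carbon the nucleophile and the polyenal the electrophile, and keeps the sensitive polyene out of all ring B chemistry. The forward step must be γ‑selective, give the Z alkene on elimination, and not ionise C2'–O1'.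

23 from 22, 22 from 21, 21 from 19: water is added back across C3'=C3a', then C2–C3 and C2–O1 of the lactone are cut (loss of CO), then the C–I bond is returned to an alkyne. A propargylic alcohol is the simplest butenolide precursor, because hydroxyl‑directed hydroalumination puts the metal on the alkyne carbon next to C2'. Dehydration comes after the lactone, since the dehydrating agent would attack a free primary alcohol and since the aluminium hydride and iodine then never meet the doubly allylic ether. The forward steps need a regio‑ and stereoselective hydroalumination; the dehydration is regiospecific by structure.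

19 from 18: the O1'–C7a' bond is cut. This removes the ring, the quaternary ether centre and the trans O1'/C6'‑O relation in one operation and traces C7a' back to an epoxide face. The forward step must attack C7a', not C3a', and must beat elimination and skeletal rearrangement.

18 from 17, 16, 15, 14 and 13: the two epoxide C–O bonds are cut and the protecting groups rearranged. The epoxide has to be delivered by the C6' hydroxyl. A silyl ether there cannot bind vanadium, and a free C2' hydroxyl, which is also homoallylic, would compete as director with no predictable face. Therefore the C2' and primary hydroxyls are acetylated (14), the C6' silyl group is removed (15), the epoxide is installed (16), C6' is silylated again (17) and the acetates are removed (18). The primary propargylic hydroxyl is left free in 18: it cannot bend back across the linear alkyne to reach the epoxide and it is needed free for hydroalumination, so no later differentiation of two silyl ethers is required. The cost is four simple protecting‑group steps.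

13 from 12, and 12 from 9 and 10: the C2'–H bond and the C2'–C(sp) bond are cut. C2' is set by a catalyst and is therefore independent of the ring stereocentre. The ketone comes from an acetylide and a Weinreb amide. The reduction must run without base because the ynone is β,γ‑unsaturated.

9 from 8, and 8 from 5 and 6: the amide C–N bond and the ring C(sp2)–CH2 bond are cut. The enol triflate fixes the position of the tetrasubstituted alkene, which an aldol–dehydration sequence would not. The forward coupling must cope with a hindered triflate.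

32 from 30 and 31, then 29, 28, 26 with 27, 25, and finally 5 with 24: C2=C3 of the chain (Wittig), C6=C7 (Horner–Wadsworth–Emmons) and the ring–alkyne bond (Sonogashira) are cut. Each olefination uses a stabilised reagent that should give the E alkene, and 24 brings its E alkene with it. The cost is two redox adjustments.

5 from 4, 3, 2 and 1: the C–OTf bond is cut, then the stereochemistry is traced to two reductions of the prochiral enedione 1. The C=C reduction sets C6, the C6 centre and the axial methyl steer the hydride at C4, and C6 is then erased in the enol triflate. 5 serves both rings.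

## Other disconnections considered

Alternative 1: The lactone is cut at C2–C3 and C2–O1, which leads back to the (Z)‑β‑iodoenone A1 and carbon monoxide. In the forward step zerovalent palladium inserts into the C–I bond of A1, CO inserts, and the enol oxygen of the ketone is acylated to give the ylidenebutenolide A2. In its favour, the lactone ring and the exocyclic alkene form in one step, and the Z geometry follows from ring closure and not from an elimination. Against it here, A1 already contains the complete ring B, so the C7a' and C2' problems are untouched and an epoxide opening or an equivalent would still be needed. A1 also has to be made as a single vinyl iodide isomer next to a skipped enone that can move into conjugation, and A2 still needs three or more steps to attach the rest of the polyene and ring A. On structure it is the better plan for the ylidene geometry. On mechanism it is the equal of the chosen plan, since both use the same acylpalladium lactonisation. On step economy it is not shorter, and it moves polyene olefinations to a stage where ring B and the enol lactone are already present.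

Alternative 2: The O1'–C2' bond is cut, which leads back to the allenol A3 with the tertiary hydroxyl on C7a' and an allene from C3a' to C2'. In the forward step a silver or gold cation activates the distal allene bond, the hydroxyl adds in a 5‑endo mode and protodemetalation gives the dihydrofuran A4. In its favour, the C3'=C3a' alkene is formed directly, so no dehydration is needed; no tertiary cation is involved; and C2' comes from the allene axis by a stereospecific anti addition. Against it here, A3 needs a defined allene axis and a tertiary carbinol at C7a' trans to the C6' oxygen, which is the same quaternary‑centre problem moved to an earlier compound and now without an inversion to relay it from C6'. The metal can also racemise the axis, and the furan in A4 must afterwards be oxidised regioselectively to the 3‑substituted butenolide. On structure it is the better plan for the ring B alkene. On mechanism it is the equal of the chosen plan in that C2' is set by a reagent‑controlled element. On step economy it saves the dehydration but adds the axis control and the furan oxidation, so no net gain is expected.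

Alternative 3: The O1–C2 bond is cut, which leads back to the hydroxymethyl cyclopropenone A5. In the forward step catalytic PPh3 adds to the ring carbon that bears CH2OH, the three‑membered ring opens to a ketene ylide, the hydroxyl adds to the ketene carbon and the phosphine is released, giving A6. A6 is the same compound as 23 of the chosen route. In its favour, the step is neutral and free of metal and CO, and it is driven by ring strain. Against it here, A5 must be built from the same alkyne by carbene addition and hydrolysis, a sequence that would also attack the electron‑rich ring alkene or a free hydroxyl. Only addition at one of the two ring carbons is productive. Ring B is again untouched. On structure it is the equal of the chosen plan, since it delivers the same intermediate. On mechanism it is the better plan in that it avoids CO and palladium. On step economy it is the equal, since it replaces steps 15 and 16 by a sequence of similar length, and it has less support on hindered, oxygenated substrates.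

Key step: step 14

## Route

Step 1
Reactants: 1 ketoisophorone
Product: 2 (6R)‑2,2,6‑trimethylcyclohexane‑1,4‑dione
Conditions: ene reductase (old yellow enzyme OYE2), NADP+ (cat.), glucose dehydrogenase, D‑glucose, phosphate buffer pH 7, 30 °C
Reagents that add atoms: none
Why: Enzymatic asymmetric conjugate reduction: the flavin delivers hydride to the unsubstituted alkene carbon and the enzyme protonates the methyl‑bearing carbon from one face, which should set the (6R) centre; the carbonyl groups are not reduced.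

Step 2
Reactants: 2 (6R)‑2,2,6‑trimethylcyclohexane‑1,4‑dione
Product: 3 (4R,6R)‑4‑hydroxy‑2,2,6‑trimethylcyclohexan‑1‑one
Conditions: LiBH(s‑Bu)3, THF, −78 °C; aqueous work‑up
Reagents that add atoms: none
Why: Diastereoselective ketone reduction under steric approach control: C1 is shielded by a quaternary and a tertiary neighbour, and at C4 the bulky borohydride should enter equatorially, away from the axial C2 methyl, so that the hydroxyl becomes axial and trans to the equatorial C6 methyl, which is (4R).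

Step 3
Reactants: 3 (4R,6R)‑4‑hydroxy‑2,2,6‑trimethylcyclohexan‑1‑one
Product: 4 (4R,6R)‑4‑(TBSO)‑2,2,6‑trimethylcyclohexan‑1‑one
Conditions: TBSCl, imidazole, DMF, rt
Reagents that add atoms: tert‑butyldimethylsilyl chloride, CC(C)(C)[Si](C)(C)Cl
Why: Silylation of a secondary alcohol; the ether survives the amide base, organozinc, Grignard and organolithium reagents that follow.

Step 4
Reactants: 4 (4R,6R)‑4‑(TBSO)‑2,2,6‑trimethylcyclohexan‑1‑one
Product: 5 (4R)‑4‑(TBSO)‑2,6,6‑trimethylcyclohex‑1‑en‑1‑yl trifluoromethanesulfonate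
Conditions: LiN(i‑Pr)2, THF, −78 → 0 °C; then PhNTf2, −78 → 0 °C
Reagents that add atoms: N‑phenylbis(trifluoromethanesulfonimide), O=S(=O)(N(c1ccccc1)S(=O)(=O)C(F)(F)F)C(F)(F)F
Why: Only C6 carries an α‑hydrogen, so enolisation and O‑sulfonylation can give one enol triflate; the C6 centre disappears and C4 alone carries the chirality.

Step 5
Reactants: 5 (4R)‑4‑(TBSO)‑2,6,6‑trimethylcyclohex‑1‑en‑1‑yl trifluoromethanesulfonate; 6 ethyl bromoacetate
Product: 8 ethyl 2‑[(4R)‑4‑(TBSO)‑2,6,6‑trimethylcyclohex‑1‑en‑1‑yl]acetate, via Reformatsky reagent ethyl (bromozincio)acetate 7 (not isolated)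
Conditions: 6, Zn dust (Me3SiCl‑activated), THF, 45 °C; then 5, Pd(PPh3)4 (5 mol%), THF–DMPU, 65 °C
Reagents that add atoms: none
Why: Negishi‑type coupling of a zinc ester enolate with an enol triflate: oxidative addition to zerovalent palladium, transmetalation and reductive elimination; the alkene stays where the triflate fixed it, which gives the β,γ‑unsaturated ester.

Step 6
Reactants: 8 ethyl 2‑[(4R)‑4‑(TBSO)‑2,6,6‑trimethylcyclohex‑1‑en‑1‑yl]acetate
Product: 9 2‑[(4R)‑4‑(TBSO)‑2,6,6‑trimethylcyclohex‑1‑en‑1‑yl]‑N‑methoxy‑N‑methylacetamide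
Conditions: MeNH(OMe)·HCl, i‑PrMgCl, THF, −20 → 0 °C
Reagents that add atoms: N,O‑dimethylhydroxylamine hydrochloride, CNOC.Cl
Why: Aminolysis of the ester by the chloromagnesium amide (Weinreb amide formation); the low temperature should keep the tetrasubstituted alkene out of conjugation.

Step 7
Reactants: 9 2‑[(4R)‑4‑(TBSO)‑2,6,6‑trimethylcyclohex‑1‑en‑1‑yl]‑N‑methoxy‑N‑methylacetamide; 10 propargyl alcohol
Product: 12 1‑[(4R)‑4‑(TBSO)‑2,6,6‑trimethylcyclohex‑1‑en‑1‑yl]‑5‑hydroxypent‑3‑yn‑2‑one, via dilithiated prop‑2‑yn‑1‑ol 11 (not isolated)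
Conditions: 10 (3 equiv), n‑BuLi (6 equiv), THF, −78 → −20 °C; then 9, −78 → 0 °C; aqueous work‑up
Reagents that add atoms: none
Why: Acetylide addition to a Weinreb amide; the chelated tetrahedral intermediate prevents a second addition, and the lithium alkoxide end of the reagent is a spectator, so the primary hydroxyl needs no protecting group.

Step 8
Reactants: 12 1‑[(4R)‑4‑(TBSO)‑2,6,6‑trimethylcyclohex‑1‑en‑1‑yl]‑5‑hydroxypent‑3‑yn‑2‑one
Product: 13 (2R)‑1‑[(4R)‑4‑(TBSO)‑2,6,6‑trimethylcyclohex‑1‑en‑1‑yl]pent‑3‑yne‑2,5‑diol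
Conditions: Ru(p‑cymene)[(R,R)‑TsDPEN] (16‑electron amido complex, 2 mol%, made beforehand from RuCl(p‑cymene)[(R,R)‑TsDPEN] and KOH), i‑PrOH, rt
Reagents that add atoms: none
Why: Noyori asymmetric transfer hydrogenation of an alkynyl ketone: hydride and proton pass from the ruthenium hydride–amine through a six‑membered transition state in which the alkyne lies next to the arene ligand, so the (R,R) ligand should give the (2R) carbinol whatever the remote ring centre; no base is present to move the alkene.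

Step 9
Reactants: 13 (2R)‑1‑[(4R)‑4‑(TBSO)‑2,6,6‑trimethylcyclohex‑1‑en‑1‑yl]pent‑3‑yne‑2,5‑diol
Product: 14 (2R)‑1‑[(4R)‑4‑(TBSO)‑2,6,6‑trimethylcyclohex‑1‑en‑1‑yl]pent‑3‑yne‑2,5‑diyl diacetate
Conditions: Ac2O, pyridine, DMAP (cat.), CH2Cl2, 0 °C → rt
Reagents that add atoms: acetic anhydride, CC(=O)OC(C)=O
Why: Acylation of both propargylic hydroxyls; the C2' acetate cannot bind vanadium, so the later epoxidation is steered by C6' alone.

Step 10
Reactants: 14 (2R)‑1‑[(4R)‑4‑(TBSO)‑2,6,6‑trimethylcyclohex‑1‑en‑1‑yl]pent‑3‑yne‑2,5‑diyl diacetate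
Product: 15 (2R)‑1‑[(4R)‑4‑hydroxy‑2,6,6‑trimethylcyclohex‑1‑en‑1‑yl]pent‑3‑yne‑2,5‑diyl diacetate
Conditions: HF·pyridine, pyridine, THF, 0 °C → rt
Reagents that add atoms: none
Why: Fluoride cleavage of the secondary silyl ether; acetates, alkyne and alkene are inert to buffered HF.

Step 11
Reactants: 15 (2R)‑1‑[(4R)‑4‑hydroxy‑2,6,6‑trimethylcyclohex‑1‑en‑1‑yl]pent‑3‑yne‑2,5‑diyl diacetate
Product: 16 (2R)‑1‑[(1R,4S,6S)‑4‑hydroxy‑2,2,6‑trimethyl‑7‑oxabicyclo[4.1.0]heptan‑1‑yl]pent‑3‑yne‑2,5‑diyl diacetate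
Conditions: VO(acac)2 (5 mol%), t‑BuOOH (anhydrous, in decane), CH2Cl2, 0 °C → rt
Reagents that add atoms: tert‑butyl hydroperoxide, CC(C)(C)OO
Why: Hydroxyl‑directed epoxidation of a cyclic homoallylic alcohol: the C6' alkoxide binds pentavalent vanadium and passes the peroxide oxygen to the alkene face on its own side, which should set C3a' and C7a' syn to the hydroxyl.

Step 12
Reactants: 16 (2R)‑1‑[(1R,4S,6S)‑4‑hydroxy‑2,2,6‑trimethyl‑7‑oxabicyclo[4.1.0]heptan‑1‑yl]pent‑3‑yne‑2,5‑diyl diacetate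
Product: 17 (2R)‑1‑[(1R,4S,6S)‑4‑(TBSO)‑2,2,6‑trimethyl‑7‑oxabicyclo[4.1.0]heptan‑1‑yl]pent‑3‑yne‑2,5‑diyl diacetate
Conditions: TBSCl, imidazole, DMF, rt
Reagents that add atoms: tert‑butyldimethylsilyl chloride, CC(C)(C)[Si](C)(C)Cl
Why: Silylation of the only free hydroxyl under buffered conditions that leave the epoxide closed; the ether keeps C6' out of the cyclisation and out of the later dehydration.

Step 13
Reactants: 17 (2R)‑1‑[(1R,4S,6S)‑4‑(TBSO)‑2,2,6‑trimethyl‑7‑oxabicyclo[4.1.0]heptan‑1‑yl]pent‑3‑yne‑2,5‑diyl diacetate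
Product: 18 (2R)‑1‑[(1R,4S,6S)‑4‑(TBSO)‑2,2,6‑trimethyl‑7‑oxabicyclo[4.1.0]heptan‑1‑yl]pent‑3‑yne‑2,5‑diol
Conditions: K2CO3 (cat.), MeOH, 0 °C
Reagents that add atoms: none
Why: Transesterification of both acetates; under base an alkoxide does not open a fully substituted epoxide, and the 3,4‑epoxy alcohol has no Payne pathway.

Step 14
Reactants: 18 (2R)‑1‑[(1R,4S,6S)‑4‑(TBSO)‑2,2,6‑trimethyl‑7‑oxabicyclo[4.1.0]heptan‑1‑yl]pent‑3‑yne‑2,5‑diol
Product: 19 (2R,3aR,6S,7aR)‑6‑(TBSO)‑2‑(3‑hydroxyprop‑1‑yn‑1‑yl)‑4,4,7a‑trimethyloctahydro‑1‑benzofuran‑3a‑ol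
Conditions: (+)‑camphor‑10‑sulfonic acid (10 mol%), CH2Cl2, 0 °C → rt (BF3·OEt2, CH2Cl2, −78 °C as a second choice)
Reagents that add atoms: none
Why: The acid protonates the epoxide oxygen, the C7a'–O bond stretches with positive charge building on the tertiary C7a', the C2' hydroxyl attacks that carbon from the side opposite the leaving oxygen, and the proton is lost. The closest known reaction type is the acid‑promoted opening of 3,4‑epoxy alcohols at the more substituted distal carbon to tetrahydrofurans. The tetrahydrofuran closes in the 5‑endo mode, with both epoxide carbons in the new ring, and this is preferred over 4‑exo closure to an oxetane at C3a' because of ring strain. The one new centre, C7a', is formed with inversion; the control element is the C3'–C2' arm, which sits on C3a' anti to the epoxide oxygen and can reach only the rear of the C7a'–O bond, so a cis‑fused ring with O1' trans to the C6' oxygen must result. C7a' is thus relayed from C6' through the syn epoxide, C3a' keeps its oxygen with retention, and C2' is untouched because its oxygen is the nucleophile. The step needs regioselectivity for C7a' over C3a' and chemoselectivity over elimination and Meinwald‑type rearrangement. The substrate secures these through the internal nucleophile held within reach, the silyl ether on C6', and a primary hydroxyl that cannot bend back across the linear alkyne. Even a partly cationic course should be funnelled to the same product, because the arm can reach only one face of C7a'.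

Step 15
Reactants: 19 (2R,3aR,6S,7aR)‑6‑(TBSO)‑2‑(3‑hydroxyprop‑1‑yn‑1‑yl)‑4,4,7a‑trimethyloctahydro‑1‑benzofuran‑3a‑ol
Product: 21 (2R,3aR,6S,7aR)‑6‑(TBSO)‑2‑[(1Z)‑3‑hydroxy‑1‑iodoprop‑1‑en‑1‑yl]‑4,4,7a‑trimethyloctahydro‑1‑benzofuran‑3a‑ol, via cyclic sodium vinylalanate 20 (not isolated)
Conditions: NaAlH2(OCH2CH2OCH3)2 (4 equiv), THF, 0 °C → rt; then EtOAc, −78 °C; I2, THF, −78 → 0 °C
Reagents that add atoms: iodine, [I][I]
Why: Hydroxyl‑directed trans‑hydroalumination of a propargylic alcohol followed by iodinolysis with retention: hydrogen goes to the alkyne carbon next to CH2O and aluminium to the carbon next to C2', which fixes the (Z)‑iodoalkene; the tertiary hydroxyl only consumes hydride.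

Step 16
Reactants: 21 (2R,3aR,6S,7aR)‑6‑(TBSO)‑2‑[(1Z)‑3‑hydroxy‑1‑iodoprop‑1‑en‑1‑yl]‑4,4,7a‑trimethyloctahydro‑1‑benzofuran‑3a‑ol
Product: 22 3‑[(2R,3aR,6S,7aR)‑6‑(TBSO)‑3a‑hydroxy‑4,4,7a‑trimethyloctahydro‑1‑benzofuran‑2‑yl]furan‑2(5H)‑one
Conditions: Pd(PPh3)4 (5 mol%), CO (1 atm), K2CO3, THF, 50 °C
Reagents that add atoms: carbon monoxide, [C-]#[O+]
Why: Carbonylative lactonisation: oxidative addition of the vinyl iodide to zerovalent palladium, CO insertion, and capture of the acylpalladium by the cis allylic hydroxyl; the tertiary hydroxyl is too far and too hindered to compete.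

Step 17
Reactants: 22 3‑[(2R,3aR,6S,7aR)‑6‑(TBSO)‑3a‑hydroxy‑4,4,7a‑trimethyloctahydro‑1‑benzofuran‑2‑yl]furan‑2(5H)‑one
Product: 23 3‑[(2R,6S,7aR)‑6‑(TBSO)‑4,4,7a‑trimethyl‑2,4,5,6,7,7a‑hexahydro‑1‑benzofuran‑2‑yl]furan‑2(5H)‑one
Conditions: Burgess reagent (MeO2C–N(−)–SO2–N(+)Et3), toluene, 50 °C
Reagents that add atoms: none
Why: Burgess dehydration: the tertiary sulfamate undergoes a syn elimination under neutral conditions; C4' and C7a' carry no hydrogen, so the alkene can form only toward C3'.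

Step 18
Reactants: 5 (4R)‑4‑(TBSO)‑2,6,6‑trimethylcyclohex‑1‑en‑1‑yl trifluoromethanesulfonate; 24 (2E)‑3‑methylpent‑2‑en‑4‑yn‑1‑ol
Product: 25 (2E)‑5‑[(4R)‑4‑(TBSO)‑2,6,6‑trimethylcyclohex‑1‑en‑1‑yl]‑3‑methylpent‑2‑en‑4‑yn‑1‑ol
Conditions: Pd(PPh3)4 (5 mol%), CuI (10 mol%), i‑Pr2NH, DMF, rt → 50 °C
Reagents that add atoms: none
Why: Sonogashira coupling of the enol triflate with a terminal alkyne; the E alkene of 24 is carried over unchanged.

Step 19
Reactants: 25 (2E)‑5‑[(4R)‑4‑(TBSO)‑2,6,6‑trimethylcyclohex‑1‑en‑1‑yl]‑3‑methylpent‑2‑en‑4‑yn‑1‑ol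
Product: 26 (2E)‑5‑[(4R)‑4‑(TBSO)‑2,6,6‑trimethylcyclohex‑1‑en‑1‑yl]‑3‑methylpent‑2‑en‑4‑ynal
Conditions: MnO2 (activated, excess), CH2Cl2, rt, dark
Reagents that add atoms: none
Why: Selective oxidation of an allylic alcohol to the enal on the MnO2 surface, without over‑oxidation.

Step 20
Reactants: 26 (2E)‑5‑[(4R)‑4‑(TBSO)‑2,6,6‑trimethylcyclohex‑1‑en‑1‑yl]‑3‑methylpent‑2‑en‑4‑ynal; 27 triethyl 4‑phosphonocrotonate
Product: 28 ethyl (2E,4E,6E)‑9‑[(4R)‑4‑(TBSO)‑2,6,6‑trimethylcyclohex‑1‑en‑1‑yl]‑7‑methylnona‑2,4,6‑trien‑8‑ynoate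
Conditions: 27, LiN(SiMe3)2, THF, −78 °C; then 26, −78 → 0 °C, dark
Reagents that add atoms: none
Why: Horner–Wadsworth–Emmons olefination with a vinylogous stabilised phosphonate; reversible addition should favour the E alkene, and the E alkene of the crotonate is retained.

Step 21
Reactants: 28 ethyl (2E,4E,6E)‑9‑[(4R)‑4‑(TBSO)‑2,6,6‑trimethylcyclohex‑1‑en‑1‑yl]‑7‑methylnona‑2,4,6‑trien‑8‑ynoate
Product: 29 (2E,4E,6E)‑9‑[(4R)‑4‑(TBSO)‑2,6,6‑trimethylcyclohex‑1‑en‑1‑yl]‑7‑methylnona‑2,4,6‑trien‑8‑yn‑1‑ol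
Conditions: i‑Bu2AlH (2.5 equiv), CH2Cl2, −78 °C; aq. KNaC4H4O6 (potassium sodium tartrate)
Reagents that add atoms: none
Why: 1,2‑Reduction of the conjugated ester to the allylic alcohol; the aluminium hydride does not touch the polyenyne at low temperature.

Step 22
Reactants: 29 (2E,4E,6E)‑9‑[(4R)‑4‑(TBSO)‑2,6,6‑trimethylcyclohex‑1‑en‑1‑yl]‑7‑methylnona‑2,4,6‑trien‑8‑yn‑1‑ol
Product: 30 (2E,4E,6E)‑9‑[(4R)‑4‑(TBSO)‑2,6,6‑trimethylcyclohex‑1‑en‑1‑yl]‑7‑methylnona‑2,4,6‑trien‑8‑ynal
Conditions: MnO2 (activated, excess), CH2Cl2, rt, dark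
Reagents that add atoms: none
Why: Allylic oxidation to the polyenal under neutral conditions.

Step 23
Reactants: 30 (2E,4E,6E)‑9‑[(4R)‑4‑(TBSO)‑2,6,6‑trimethylcyclohex‑1‑en‑1‑yl]‑7‑methylnona‑2,4,6‑trien‑8‑ynal; 31 2‑(triphenylphosphoranylidene)propanal
Product: 32 (2E,4E,6E,8E)‑11‑[(4R)‑4‑(TBSO)‑2,6,6‑trimethylcyclohex‑1‑en‑1‑yl]‑2,9‑dimethylundeca‑2,4,6,8‑tetraen‑10‑ynal
Conditions: 31, toluene, 80 °C, dark
Reagents that add atoms: none
Why: Wittig reaction with a stabilised α‑branched ylide, which should give the E trisubstituted alkene; the α‑methyl enal formed is less reactive than 30, so a second homologation should not follow.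

Step 24
Reactants: 23 3‑[(2R,6S,7aR)‑6‑(TBSO)‑4,4,7a‑trimethyl‑2,4,5,6,7,7a‑hexahydro‑1‑benzofuran‑2‑yl]furan‑2(5H)‑one; 32 (2E,4E,6E,8E)‑11‑[(4R)‑4‑(TBSO)‑2,6,6‑trimethylcyclohex‑1‑en‑1‑yl]‑2,9‑dimethylundeca‑2,4,6,8‑tetraen‑10‑ynal
Product: 35 (5Z)‑3‑[(2R,6S,7aR)‑6‑(TBSO)‑4,4,7a‑trimethyl‑2,4,5,6,7,7a‑hexahydro‑1‑benzofuran‑2‑yl]‑5‑[(2E,4E,6E,8E)‑11‑[(4R)‑4‑(TBSO)‑2,6,6‑trimethylcyclohex‑1‑en‑1‑yl]‑2,9‑dimethylundeca‑2,4,6,8‑tetraen‑10‑yn‑1‑ylidene]furan‑2(5H)‑one, via silyloxyfuran 33 (not isolated), via silyl aldol adduct 34 (not isolated)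
Conditions: TBSOTf (1.3 equiv), i‑Pr2NEt (3 equiv), CH2Cl2, −78 → 0 °C; then 32; then DBU, 0 °C → rt, dark
Reagents that add atoms: none
Why: Vinylogous Mukaiyama aldol condensation: the butenolide is silylated to the 2‑silyloxyfuran, which adds through C5 to the silyl‑activated aldehyde, and DBU then removes silanol by an E1cB elimination through the dienolate. The reversible elimination should favour the less crowded Z ylidene, and the excess amine keeps the medium from ionising the C2'–O1' bond.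

Step 25
Reactants: 35 bis‑TBS ether of the target (name as in step 24)
Product: 36 (5Z)‑3‑[(2R,6S,7aR)‑6‑hydroxy‑4,4,7a‑trimethyl‑2,4,5,6,7,7a‑hexahydro‑1‑benzofuran‑2‑yl]‑5‑[(2E,4E,6E,8E)‑11‑[(4R)‑4‑hydroxy‑2,6,6‑trimethylcyclohex‑1‑en‑1‑yl]‑2,9‑dimethylundeca‑2,4,6,8‑tetraen‑10‑yn‑1‑ylidene]furan‑2(5H)‑one (CNP0300047.2)
Conditions: Bu4NF, AcOH (1:1), THF, 0 °C → rt, dark
Reagents that add atoms: none
Why: Fluoride cleavage of both secondary silyl ethers; the acetic acid buffer protects the enol lactone from alkoxide and is too weak to ionise the allylic ether at C2'.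

## Compound list

1 | ketoisophorone (2,6,6‑trimethylcyclohex‑2‑ene‑1,4‑dione) | CC1=CC(=O)CC(C)(C)C1=O | starting material
2 | (6R)‑2,2,6‑trimethylcyclohexane‑1,4‑dione | C[C@@H]1CC(=O)CC(C)(C)C1=O | intermediate
3 | (4R,6R)‑4‑hydroxy‑2,2,6‑trimethylcyclohexan‑1‑one | C[C@@H]1C[C@@H](O)CC(C)(C)C1=O | intermediate
4 | (4R,6R)‑4‑(TBSO)‑2,2,6‑trimethylcyclohexan‑1‑one | C[C@@H]1C[C@@H](O[Si](C)(C)C(C)(C)C)CC(C)(C)C1=O | intermediate
5 | (4R)‑4‑(TBSO)‑2,6,6‑trimethylcyclohex‑1‑en‑1‑yl trifluoromethanesulfonate | CC1=C(OS(=O)(=O)C(F)(F)F)C(C)(C)C[C@H](O[Si](C)(C)C(C)(C)C)C1 | intermediate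
6 | ethyl bromoacetate | CCOC(=O)CBr | starting material
7 | ethyl (bromozincio)acetate | CCOC(=O)C[Zn]Br | intermediate
8 | ethyl 2‑[(4R)‑4‑(TBSO)‑2,6,6‑trimethylcyclohex‑1‑en‑1‑yl]acetate | CCOC(=O)CC1=C(C)C[C@@H](O[Si](C)(C)C(C)(C)C)CC1(C)C | intermediate
9 | 2‑[(4R)‑4‑(TBSO)‑2,6,6‑trimethylcyclohex‑1‑en‑1‑yl]‑N‑methoxy‑N‑methylacetamide | CON(C)C(=O)CC1=C(C)C[C@@H](O[Si](C)(C)C(C)(C)C)CC1(C)C | intermediate
10 | propargyl alcohol (prop‑2‑yn‑1‑ol) | C#CCO | starting material
11 | dilithiated prop‑2‑yn‑1‑ol | [Li]C#CCO[Li] | intermediate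
12 | 1‑[(4R)‑4‑(TBSO)‑2,6,6‑trimethylcyclohex‑1‑en‑1‑yl]‑5‑hydroxypent‑3‑yn‑2‑one | OCC#CC(=O)CC1=C(C)C[C@@H](O[Si](C)(C)C(C)(C)C)CC1(C)C | intermediate
13 | (2R)‑1‑[(4R)‑4‑(TBSO)‑2,6,6‑trimethylcyclohex‑1‑en‑1‑yl]pent‑3‑yne‑2,5‑diol | OCC#C[C@H](O)CC1=C(C)C[C@@H](O[Si](C)(C)C(C)(C)C)CC1(C)C | intermediate
14 | (2R)‑1‑[(4R)‑4‑(TBSO)‑2,6,6‑trimethylcyclohex‑1‑en‑1‑yl]pent‑3‑yne‑2,5‑diyl diacetate | CC(=O)OCC#C[C@H](OC(C)=O)CC1=C(C)C[C@@H](O[Si](C)(C)C(C)(C)C)CC1(C)C | intermediate
15 | (2R)‑1‑[(4R)‑4‑hydroxy‑2,6,6‑trimethylcyclohex‑1‑en‑1‑yl]pent‑3‑yne‑2,5‑diyl diacetate | CC(=O)OCC#C[C@H](OC(C)=O)CC1=C(C)C[C@@H](O)CC1(C)C | intermediate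
16 | (2R)‑1‑[(1R,4S,6S)‑4‑hydroxy‑2,2,6‑trimethyl‑7‑oxabicyclo[4.1.0]heptan‑1‑yl]pent‑3‑yne‑2,5‑diyl diacetate | CC(=O)OCC#C[C@H](OC(C)=O)C[C@]12O[C@@]1(C)C[C@@H](O)CC2(C)C | intermediate
17 | (2R)‑1‑[(1R,4S,6S)‑4‑(TBSO)‑2,2,6‑trimethyl‑7‑oxabicyclo[4.1.0]heptan‑1‑yl]pent‑3‑yne‑2,5‑diyl diacetate | CC(=O)OCC#C[C@H](OC(C)=O)C[C@]12O[C@@]1(C)C[C@@H](O[Si](C)(C)C(C)(C)C)CC2(C)C | intermediate
18 | (2R)‑1‑[(1R,4S,6S)‑4‑(TBSO)‑2,2,6‑trimethyl‑7‑oxabicyclo[4.1.0]heptan‑1‑yl]pent‑3‑yne‑2,5‑diol | OCC#C[C@H](O)C[C@]12O[C@@]1(C)C[C@@H](O[Si](C)(C)C(C)(C)C)CC2(C)C | intermediate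
19 | (2R,3aR,6S,7aR)‑6‑(TBSO)‑2‑(3‑hydroxyprop‑1‑yn‑1‑yl)‑4,4,7a‑trimethyloctahydro‑1‑benzofuran‑3a‑ol | OCC#C[C@H]1C[C@@]2(O)C(C)(C)C[C@H](O[Si](C)(C)C(C)(C)C)C[C@@]2(C)O1 | intermediate
20 | cyclic sodium alkoxy(vinyl)bis(2‑methoxyethoxy)aluminate of 19 (aluminium on the alkene carbon next to C2'; tertiary hydroxyl drawn neutral) | [Na+].COCCO[Al-]1(OCCOC)OCC=C1[C@H]3C[C@@]4(O)C(C)(C)C[C@H](O[Si](C)(C)C(C)(C)C)C[C@@]4(C)O3 | intermediate
21 | (2R,3aR,6S,7aR)‑6‑(TBSO)‑2‑[(1Z)‑3‑hydroxy‑1‑iodoprop‑1‑en‑1‑yl]‑4,4,7a‑trimethyloctahydro‑1‑benzofuran‑3a‑ol | OC/C=C(\I)[C@H]1C[C@@]2(O)C(C)(C)C[C@H](O[Si](C)(C)C(C)(C)C)C[C@@]2(C)O1 | intermediate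
22 | 3‑[(2R,3aR,6S,7aR)‑6‑(TBSO)‑3a‑hydroxy‑4,4,7a‑trimethyloctahydro‑1‑benzofuran‑2‑yl]furan‑2(5H)‑one | O=C1OCC=C1[C@H]2C[C@@]3(O)C(C)(C)C[C@H](O[Si](C)(C)C(C)(C)C)C[C@@]3(C)O2 | intermediate
23 | 3‑[(2R,6S,7aR)‑6‑(TBSO)‑4,4,7a‑trimethyl‑2,4,5,6,7,7a‑hexahydro‑1‑benzofuran‑2‑yl]furan‑2(5H)‑one | O=C1OCC=C1[C@H]2C=C3C(C)(C)C[C@H](O[Si](C)(C)C(C)(C)C)C[C@@]3(C)O2 | intermediate
24 | (2E)‑3‑methylpent‑2‑en‑4‑yn‑1‑ol | C#C/C(C)=C/CO | starting material
25 | (2E)‑5‑[(4R)‑4‑(TBSO)‑2,6,6‑trimethylcyclohex‑1‑en‑1‑yl]‑3‑methylpent‑2‑en‑4‑yn‑1‑ol | CC1=C(C#C/C(C)=C/CO)C(C)(C)C[C@H](O[Si](C)(C)C(C)(C)C)C1 | intermediate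
26 | (2E)‑5‑[(4R)‑4‑(TBSO)‑2,6,6‑trimethylcyclohex‑1‑en‑1‑yl]‑3‑methylpent‑2‑en‑4‑ynal | CC1=C(C#C/C(C)=C/C=O)C(C)(C)C[C@H](O[Si](C)(C)C(C)(C)C)C1 | intermediate
27 | triethyl 4‑phosphonocrotonate | CCOC(=O)/C=C/CP(=O)(OCC)OCC | starting material
28 | ethyl (2E,4E,6E)‑9‑[(4R)‑4‑(TBSO)‑2,6,6‑trimethylcyclohex‑1‑en‑1‑yl]‑7‑methylnona‑2,4,6‑trien‑8‑ynoate | CC1=C(C#C/C(C)=C/C=C/C=C/C(=O)OCC)C(C)(C)C[C@H](O[Si](C)(C)C(C)(C)C)C1 | intermediate
29 | (2E,4E,6E)‑9‑[(4R)‑4‑(TBSO)‑2,6,6‑trimethylcyclohex‑1‑en‑1‑yl]‑7‑methylnona‑2,4,6‑trien‑8‑yn‑1‑ol | CC1=C(C#C/C(C)=C/C=C/C=C/CO)C(C)(C)C[C@H](O[Si](C)(C)C(C)(C)C)C1 | intermediate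
30 | (2E,4E,6E)‑9‑[(4R)‑4‑(TBSO)‑2,6,6‑trimethylcyclohex‑1‑en‑1‑yl]‑7‑methylnona‑2,4,6‑trien‑8‑ynal | CC1=C(C#C/C(C)=C/C=C/C=C/C=O)C(C)(C)C[C@H](O[Si](C)(C)C(C)(C)C)C1 | intermediate
31 | 2‑(triphenylphosphoranylidene)propanal | CC(C=O)=P(c1ccccc1)(c1ccccc1)c1ccccc1 | starting material
32 | (2E,4E,6E,8E)‑11‑[(4R)‑4‑(TBSO)‑2,6,6‑trimethylcyclohex‑1‑en‑1‑yl]‑2,9‑dimethylundeca‑2,4,6,8‑tetraen‑10‑ynal | CC1=C(C#C/C(C)=C/C=C/C=C/C=C(C)/C=O)C(C)(C)C[C@H](O[Si](C)(C)C(C)(C)C)C1 | intermediate
33 | tert‑butyl({3‑[(2R,6S,7aR)‑6‑(TBSO)‑4,4,7a‑trimethyl‑2,4,5,6,7,7a‑hexahydro‑1‑benzofuran‑2‑yl]furan‑2‑yl}oxy)dimethylsilane | CC(C)(C)[Si](C)(C)Oc1occc1[C@H]2C=C3C(C)(C)C[C@H](O[Si](C)(C)C(C)(C)C)C[C@@]3(C)O2 | intermediate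
34 | 5‑[1‑(TBSO)‑polyenynyl]furan‑2(5H)‑one adduct of 33 and 32 (both epimers at butenolide C5 and at the silyloxy carbon) | CC1=C(C#C/C(C)=C/C=C/C=C/C=C(C)/C(O[Si](C)(C)C(C)(C)C)C2C=C([C@H]3C=C4C(C)(C)C[C@H](O[Si](C)(C)C(C)(C)C)C[C@@]4(C)O3)C(=O)O2)C(C)(C)C[C@H](O[Si](C)(C)C(C)(C)C)C1 | intermediate
35 | bis‑TBS ether of the target | CC1=C(C#C/C(C)=C/C=C/C=C/C=C(C)/C=C2/C=C([C@H]3C=C4C(C)(C)C[C@H](O[Si](C)(C)C(C)(C)C)C[C@@]4(C)O3)C(=O)O2)C(C)(C)C[C@H](O[Si](C)(C)C(C)(C)C)C1 | intermediate
36 | CNP0300047.2 (name as in step 25) | CC1=C(C#C/C(C)=C/C=C/C=C/C=C(C)/C=C2/C=C([C@H]3C=C4C(C)(C)C[C@H](O)C[C@@]4(C)O3)C(=O)O2)C(C)(C)C[C@H](O)C1 | target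

## Step count and least certain steps

Total: 25 steps. Longest linear sequence: 19 steps (steps 1–17, 24 and 25); the ring A branch (steps 18–23) leaves the main line at 5.

Step 14 (key step). The most likely failure is opening of the protonated epoxide in the wrong direction: ionisation at C3a', or a Meinwald‑type shift, before the C2' oxygen arrives. Fallback from 18 to 19: the epoxide is first isomerised under non‑acidic conditions with Al(O‑i‑Pr)3 in refluxing toluene, which removes a proton from the C7a' methyl and should give the allylic alcohol (2R)‑1‑[(1R,4S)‑4‑(TBSO)‑1‑hydroxy‑2,2‑dimethyl‑6‑methylidenecyclohexyl]pent‑3‑yne‑2,5‑diol F1. The C3a' oxygen stays in place, so the relay from C6' is kept. Catalytic camphorsulfonic acid in CH2Cl2 then adds the C2' hydroxyl across the 1,1‑disubstituted alkene in the Markovnikov, 5‑exo sense. Only C7a' can carry charge, and the arm on C3a' again reaches only one face, so 19 is reached. An endocyclic C7'=C7a' isomer of F1 would converge on the same product.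

Step 11. The most likely failure is incomplete facial control or slow oxygen transfer to the hindered tetrasubstituted alkene, with oxidation of the C6' carbinol as a side path.

Step 7. The most likely failure is sluggish addition of the poorly soluble dianion, with deprotonation of the doubly activated CH2 of 9 in its place. Fallback from 9 to 12: commercial tert‑butyldimethyl(prop‑2‑yn‑1‑yloxy)silane is lithiated with n‑BuLi and added to 9 to give 5‑(TBSO)‑1‑[(4R)‑4‑(TBSO)‑2,6,6‑trimethylcyclohex‑1‑en‑1‑yl]pent‑3‑yn‑2‑one F2. The primary silyl ether is then removed selectively with HF·pyridine buffered with pyridine at 0 °C to give 12.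

Step 5. The most likely failure is slow oxidative addition and transmetalation at the hindered tetrasubstituted triflate, with protonation of the zinc enolate winning. Fallback from 4 to 8 replaces the cross‑coupling by carbonyl addition. The lithium enolate of ethyl acetate (EtOAc, LiN(i‑Pr)2, THF, −78 °C) adds to 4 to give ethyl 2‑[(4R,6R)‑4‑(TBSO)‑1‑hydroxy‑2,2,6‑trimethylcyclohexyl]acetate F3. SOCl2 in pyridine at 0 °C then dehydrates the tertiary alcohol. Allylic strain in the exocyclic conjugated ester should favour loss of the ring C6 hydrogen, which gives 8.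

Step 24. The most likely failures are ionisation of the C2'–O1' bond by the silyl triflate, with epimerisation at C2', and incomplete Z selectivity in the elimination. Fallback from 23 and 32 to 35 avoids any Lewis acid. 23 is deprotonated with LiN(SiMe3)2 in THF at −78 °C and the dienolate, blocked at C3, adds through C5 to 32 to give the aldol 5‑[(2E,4E,6E,8E)‑11‑[(4R)‑4‑(TBSO)‑2,6,6‑trimethylcyclohex‑1‑en‑1‑yl]‑1‑hydroxy‑2,9‑dimethylundeca‑2,4,6,8‑tetraen‑10‑yn‑1‑yl]‑3‑[(2R,6S,7aR)‑6‑(TBSO)‑4,4,7a‑trimethyl‑2,4,5,6,7,7a‑hexahydro‑1‑benzofuran‑2‑yl]furan‑2(5H)‑one F4. MsCl and Et3N in CH2Cl2 at 0 °C convert it into the corresponding methanesulfonate F5, which is not isolated, and DBU eliminates it to 35.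

## Further compounds

F1 | step 14 | (2R)‑1‑[(1R,4S)‑4‑(TBSO)‑1‑hydroxy‑2,2‑dimethyl‑6‑methylidenecyclohexyl]pent‑3‑yne‑2,5‑diol | OCC#C[C@H](O)C[C@@]1(O)C(C)(C)C[C@H](O[Si](C)(C)C(C)(C)C)CC1=C
F2 | step 7 | 5‑(TBSO)‑1‑[(4R)‑4‑(TBSO)‑2,6,6‑trimethylcyclohex‑1‑en‑1‑yl]pent‑3‑yn‑2‑one | CC(C)(C)[Si](C)(C)OCC#CC(=O)CC1=C(C)C[C@@H](O[Si](C)(C)C(C)(C)C)CC1(C)C
F3 | step 5 | ethyl 2‑[(4R,6R)‑4‑(TBSO)‑1‑hydroxy‑2,2,6‑trimethylcyclohexyl]acetate (both C1 epimers) | C[C@@H]1C[C@@H](O[Si](C)(C)C(C)(C)C)CC(C)(C)C1(O)CC(=O)OCC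
F4 | step 24 | aldol of 23 and 32 (name as in the fallback text; both epimers at butenolide C5 and at the carbinol carbon) | CC1=C(C#C/C(C)=C/C=C/C=C/C=C(C)/C(O)C2C=C([C@H]3C=C4C(C)(C)C[C@H](O[Si](C)(C)C(C)(C)C)C[C@@]4(C)O3)C(=O)O2)C(C)(C)C[C@H](O[Si](C)(C)C(C)(C)C)C1
F5 | step 24 | methanesulfonate of F4 | CC1=C(C#C/C(C)=C/C=C/C=C/C=C(C)/C(OS(C)(=O)=O)C2C=C([C@H]3C=C4C(C)(C)C[C@H](O[Si](C)(C)C(C)(C)C)C[C@@]4(C)O3)C(=O)O2)C(C)(C)C[C@H](O[Si](C)(C)C(C)(C)C)C1
A1 | alternative 1 | (1Z,5E)‑7‑(TBSO)‑1‑iodo‑5‑methyl‑1‑[(2R,6S,7aR)‑6‑(TBSO)‑4,4,7a‑trimethyl‑2,4,5,6,7,7a‑hexahydro‑1‑benzofuran‑2‑yl]hepta‑1,5‑dien‑3‑one | CC(C)(C)[Si](C)(C)OC/C=C(C)/CC(=O)/C=C(\I)[C@H]1C=C2C(C)(C)C[C@H](O[Si](C)(C)C(C)(C)C)C[C@@]2(C)O1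
A2 | alternative 1 | (5Z)‑5‑[(2E)‑4‑(TBSO)‑2‑methylbut‑2‑en‑1‑ylidene]‑3‑[(2R,6S,7aR)‑6‑(TBSO)‑4,4,7a‑trimethyl‑2,4,5,6,7,7a‑hexahydro‑1‑benzofuran‑2‑yl]furan‑2(5H)‑one | CC(C)(C)[Si](C)(C)OC/C=C(C)/C=C2/C=C([C@H]3C=C4C(C)(C)C[C@H](O[Si](C)(C)C(C)(C)C)C[C@@]4(C)O3)C(=O)O2
A3 | alternative 2 | (1R,5S)‑5‑(TBSO)‑2‑[2‑(furan‑3‑yl)ethenylidene]‑1,3,3‑trimethylcyclohexan‑1‑ol, (aS) allene axis (furyl on the face opposite the C7a' methyl) | [H]C(c1ccoc1)=[C@@]=C1C(C)(C)C[C@H](O[Si](C)(C)C(C)(C)C)C[C@@]1(C)O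
A4 | alternative 2 | tert‑butyl{[(2R,6S,7aR)‑2‑(furan‑3‑yl)‑4,4,7a‑trimethyl‑2,4,5,6,7,7a‑hexahydro‑1‑benzofuran‑6‑yl]oxy}dimethylsilane | o1ccc(c1)[C@H]3C=C4C(C)(C)C[C@H](O[Si](C)(C)C(C)(C)C)C[C@@]4(C)O3
A5 | alternative 3 | 2‑(hydroxymethyl)‑3‑[(2R,6S,7aR)‑6‑(TBSO)‑4,4,7a‑trimethyl‑2,4,5,6,7,7a‑hexahydro‑1‑benzofuran‑2‑yl]cycloprop‑2‑en‑1‑one | O=C1C(CO)=C1[C@H]2C=C3C(C)(C)C[C@H](O[Si](C)(C)C(C)(C)C)C[C@@]3(C)O2
A6 | alternative 3 | 3‑[(2R,6S,7aR)‑6‑(TBSO)‑4,4,7a‑trimethyl‑2,4,5,6,7,7a‑hexahydro‑1‑benzofuran‑2‑yl]furan‑2(5H)‑one | O=C1OCC=C1[C@H]3C=C4C(C)(C)C[C@H](O[Si](C)(C)C(C)(C)C)C[C@@]4(C)O3
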